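**Plan**

- Retrosynthetic cuts, in order: the C3–O bond of the secondary benzoate (made with inversion), the O–CH3 bond at C2, the two C–O bonds of the oxirane on C1 and C6, the acyl C–O bond of the primary benzoate, and last the ring C2–O and C3–O bonds, which leads back to ethyl benzoate.
- Enabling feature: the six-membered carbocycle carries one exocyclic carbon on C1, oxygen on C2 and on C3, the C4=C5 alkene and an oxirane over C1–C6. This is the oxidation pattern of a monosubstituted benzene whose ortho and meta carbons have been cis-dihydroxylated and one of whose two remaining diene bonds has been epoxidised, so an arene dioxygenase can open the synthesis.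
- Forward order: the benzene ring of ethyl benzoate becomes the carbocycle without any ring closure, the ester carbon becomes CH2OBz, the oxirane is the only ring formed (step 5), then the methyl ether and finally the C3 benzoate are installed.
- Stereochemistry: C2 comes from the enzyme and is kept. C1 and C6 are relayed from the free C2 hydroxyl in a directed epoxidation. C3 comes from the enzyme (cis to C2) and is inverted in the last step.

Key step: step 1

Remark: locants in the explanations follow the target (C1 = oxirane carbon bearing CH2OBz, C2 = OMe, C3 = OBz, C4=C5, C6 = oxirane CH, O7); compound names carry their own IUPAC locants. The SMILES of the target is read as (1R,2S,3R,6R).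

**Route**

Step 1
Reactants: 1 ethyl benzoate
Product: 2 ethyl (5S,6R)-5,6-dihydroxycyclohexa-1,3-diene-1-carboxylate
Conditions: whole cells of E. coli JM109 (pDTG601A) expressing toluene dioxygenase, IPTG induction, glucose feed (NADH recycled in the cells), air/O2 sparge, mineral salts medium pH 7, 30–35 °C; EtOAc extraction, kept cold and neutral and used at once
Reagents that add atoms: dioxygen, O=O
Why: Enzymatic arene cis-dihydroxylation: dioxygen is bound and reductively activated at the mononuclear non-heme iron centre (divalent iron in the resting state, electrons relayed from NADH through the reductase, the ferredoxin and the [2Fe-2S] cluster), and both oxygen atoms are delivered to one face of the ortho-meta bond of the arene, so that the C2–O and C3–O bonds are formed in one suprafacial event and the ring is dearomatised to the 1,3-diene. The closest known reaction type is the toluene dioxygenase oxidation of monosubstituted benzenes, which is established for alkyl benzoates. No ring is closed; the benzene ring is carried on as the carbocycle of the target. The two new stereocentres (5S and 6R) are fixed by the chiral active site, which binds the arene in one orientation, and they are cis because the addition is syn. The step needs ortho-meta regioselectivity and a single enantioface, both secured by the way the ester substituent sits in the substrate pocket, and it needs the diol to persist, which the recombinant strain secures because it lacks the diol dehydrogenase that would rearomatise it to the catechol.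

Step 2
Reactants: 2 ethyl (5S,6R)-5,6-dihydroxycyclohexa-1,3-diene-1-carboxylate
Product: 3 ethyl (5S,6R)-5-[(tert-butyldimethylsilyl)oxy]-6-hydroxycyclohexa-1,3-diene-1-carboxylate
Conditions: TBSCl (1.05 equiv), imidazole, DMF, −20 to 0 °C
Reagents that add atoms: tert-butyldimethylsilyl chloride, CC(C)(C)[Si](C)(C)Cl
Why: Regioselective monosilylation of a cis-diol: the hydroxyl next to the ester-bearing ring carbon is shielded by that substituent and hydrogen-bonded to the ester carbonyl, so the bulky silyl chloride should take the remote allylic hydroxyl, as it does in other arene cis-dihydrodiols, and no stereocentre is formed or touched.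

Step 3
Reactants: 3 ethyl (5S,6R)-5-[(tert-butyldimethylsilyl)oxy]-6-hydroxycyclohexa-1,3-diene-1-carboxylate
Product: 5 (1R,6S)-6-[(tert-butyldimethylsilyl)oxy]-2-(hydroxymethyl)cyclohexa-2,4-dien-1-ol, via dienal 4 (not isolated)
Conditions: i-Bu2AlH (3.5 equiv), CH2Cl2, −78 °C; aqueous potassium sodium tartrate (KNaC4H4O6) work-up
Reagents that add atoms: none
Why: 1,2-Reduction of a conjugated ester with i-Bu2AlH at low temperature: one equivalent is consumed by the free hydroxyl and two more take the ester through the dienal to the primary allylic alcohol without conjugate reduction, while the silyl ether and both stereocentres are left alone.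

Step 4
Reactants: 5 (1R,6S)-6-[(tert-butyldimethylsilyl)oxy]-2-(hydroxymethyl)cyclohexa-2,4-dien-1-ol; 6 benzoyl chloride
Product: 7 [(5S,6R)-5-[(tert-butyldimethylsilyl)oxy]-6-hydroxycyclohexa-1,3-dien-1-yl]methyl benzoate
Conditions: BzCl (1.05 equiv), 2,4,6-collidine, CH2Cl2, −78 to −30 °C
Reagents that add atoms: benzoyl chloride (compound 6), O=C(Cl)c1ccccc1
Why: Chemoselective acylation: the primary allylic hydroxyl should react far faster with benzoyl chloride at low temperature than the secondary hydroxyl, which is flanked by the substituted alkene carbon and the silyloxy-bearing carbon, and no stereocentre changes.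

Step 5
Reactants: 7 [(5S,6R)-5-[(tert-butyldimethylsilyl)oxy]-6-hydroxycyclohexa-1,3-dien-1-yl]methyl benzoate
Product: 8 [(1S,2S,3S,6R)-3-[(tert-butyldimethylsilyl)oxy]-2-hydroxy-7-oxabicyclo[4.1.0]hept-4-en-1-yl]methyl benzoate
Conditions: VO(acac)2 (5 mol %), t-BuOOH (anhydrous, in decane, 1.5 equiv), CH2Cl2, 0 °C to rt
Reagents that add atoms: tert-butyl hydroperoxide, CC(C)(C)OO
Why: Hydroxyl-directed epoxidation of an allylic alcohol: the secondary alkoxide binds the alkylperoxo complex of pentavalent vanadium formed from VO(acac)2 and t-BuOOH and delivers oxygen within the complex to the adjacent trisubstituted C1=C6 bond on its own face, which sets C1 and C6 together with the oxirane cis to the C2 oxygen, while the C4=C5 bond, only homoallylic to the free hydroxyl, should react much more slowly.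

Step 6
Reactants: 8 [(1S,2S,3S,6R)-3-[(tert-butyldimethylsilyl)oxy]-2-hydroxy-7-oxabicyclo[4.1.0]hept-4-en-1-yl]methyl benzoate
Product: 9 [(1R,2S,3S,6R)-3-[(tert-butyldimethylsilyl)oxy]-2-methoxy-7-oxabicyclo[4.1.0]hept-4-en-1-yl]methyl benzoate
Conditions: Me3OBF4 (3 equiv), 1,8-bis(dimethylamino)naphthalene (4 equiv), 4 Å molecular sieves, CH2Cl2, 0 °C to rt
Reagents that add atoms: trimethyloxonium tetrafluoroborate, C[O+](C)C.F[B-](F)(F)F
Why: O-Methylation with Meerwein's salt buffered by proton sponge: the neutral hydroxyl is alkylated by the oxonium salt and the acid set free is trapped by the non-nucleophilic base, so no alkoxide is formed and neither benzoate migration, silyl migration nor base-induced opening of the oxirane should occur; no stereocentre is touched, and the change of the C1 descriptor from S to R only reflects the new CIP ranking of C2.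

Step 7
Reactants: 9 [(1R,2S,3S,6R)-3-[(tert-butyldimethylsilyl)oxy]-2-methoxy-7-oxabicyclo[4.1.0]hept-4-en-1-yl]methyl benzoate
Product: 10 [(1R,2S,3S,6R)-3-hydroxy-2-methoxy-7-oxabicyclo[4.1.0]hept-4-en-1-yl]methyl benzoate
Conditions: Bu4NF (1.5 equiv), AcOH (1.5 equiv), THF, 0 °C to rt
Reagents that add atoms: none
Why: Fluoride-mediated desilylation driven by the strength of the Si–F bond, buffered with acetic acid so that the medium stays close to neutral and the benzoate and the vinyl oxirane should survive, with no stereocentre affected.

Step 8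
Reactants: 10 [(1R,2S,3S,6R)-3-hydroxy-2-methoxy-7-oxabicyclo[4.1.0]hept-4-en-1-yl]methyl benzoate; 11 benzoic acid
Product: 12 [(1R,2S,3R,6R)-3-(benzoyloxy)-2-methoxy-7-oxabicyclo[4.1.0]hept-4-en-1-yl]methyl benzoate (CNP0231490.2)
Conditions: PPh3 (1.5 equiv), DIAD (1.5 equiv), BzOH (1.5 equiv), THF, 0 °C to rt
Reagents that add atoms: benzoic acid (compound 11), OC(=O)c1ccccc1
Why: Mitsunobu esterification: the C3 hydroxyl, the only free one, is activated as its alkoxyphosphonium ion and displaced by benzoate in an SN2 reaction with inversion, which turns the cis C2/C3 arrangement inherited from the enzyme into the trans arrangement of the target (3S to 3R).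

**Compound list**

1 | ethyl benzoate | CCOC(=O)c1ccccc1 | starting material
2 | ethyl (5S,6R)-5,6-dihydroxycyclohexa-1,3-diene-1-carboxylate | O[C@H]1[C@@H](O)C=CC=C1C(=O)OCC | intermediate
3 | ethyl (5S,6R)-5-[(tert-butyldimethylsilyl)oxy]-6-hydroxycyclohexa-1,3-diene-1-carboxylate | O[C@H]1[C@@H](O[Si](C)(C)C(C)(C)C)C=CC=C1C(=O)OCC | intermediate
4 | (5S,6R)-5-[(tert-butyldimethylsilyl)oxy]-6-hydroxycyclohexa-1,3-diene-1-carbaldehyde (dienal, formed in the flask as its aluminium alkoxide, not isolated) | O[C@H]1[C@@H](O[Si](C)(C)C(C)(C)C)C=CC=C1C=O | intermediate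
5 | (1R,6S)-6-[(tert-butyldimethylsilyl)oxy]-2-(hydroxymethyl)cyclohexa-2,4-dien-1-ol | O[C@H]1[C@@H](O[Si](C)(C)C(C)(C)C)C=CC=C1CO | intermediate
6 | benzoyl chloride | O=C(Cl)c1ccccc1 | starting material
7 | [(5S,6R)-5-[(tert-butyldimethylsilyl)oxy]-6-hydroxycyclohexa-1,3-dien-1-yl]methyl benzoate | O[C@H]1[C@@H](O[Si](C)(C)C(C)(C)C)C=CC=C1COC(=O)c1ccccc1 | intermediate
8 | [(1S,2S,3S,6R)-3-[(tert-butyldimethylsilyl)oxy]-2-hydroxy-7-oxabicyclo[4.1.0]hept-4-en-1-yl]methyl benzoate | O[C@H]1[C@@H](O[Si](C)(C)C(C)(C)C)C=C[C@H]2O[C@]21COC(=O)c1ccccc1 | intermediate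
9 | [(1R,2S,3S,6R)-3-[(tert-butyldimethylsilyl)oxy]-2-methoxy-7-oxabicyclo[4.1.0]hept-4-en-1-yl]methyl benzoate | CO[C@H]1[C@@H](O[Si](C)(C)C(C)(C)C)C=C[C@H]2O[C@]21COC(=O)c1ccccc1 | intermediate
10 | [(1R,2S,3S,6R)-3-hydroxy-2-methoxy-7-oxabicyclo[4.1.0]hept-4-en-1-yl]methyl benzoate | CO[C@H]1[C@@H](O)C=C[C@H]2O[C@]21COC(=O)c1ccccc1 | intermediate
11 | benzoic acid | OC(=O)c1ccccc1 | starting material
12 | [(1R,2S,3R,6R)-3-(benzoyloxy)-2-methoxy-7-oxabicyclo[4.1.0]hept-4-en-1-yl]methyl benzoate (CNP0231490.2) | CO[C@H]1[C@H](OC(=O)c2ccccc2)C=C[C@H]2O[C@]21COC(=O)c1ccccc1 | target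

**Count and risks**

Total step count: 8. Longest linear sequence: 8 steps (1 to 12); 6 and 11 enter as purchased reagents.

Steps most likely to fail:

1. Step 6 (methylation next to the vinyl oxirane). The oxonium salt may alkylate the oxirane oxygen and trigger allylic ring opening, or the hindered carbinol between the quaternary oxirane carbon and the silyloxy carbon may be methylated too slowly. The fallback sets out from hydroxy ester 3, where no oxirane exists yet, and comes back at methyl ether 9.
   - The hydroxyl of 3 would be methylated under the same buffered oxonium conditions (or with MeI/Ag2O) to ethyl (5S,6R)-5-[(tert-butyldimethylsilyl)oxy]-6-methoxycyclohexa-1,3-diene-1-carboxylate F1.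
   - Reduction with i-Bu2AlH (CH2Cl2, −78 °C) would give [(5S,6R)-5-[(tert-butyldimethylsilyl)oxy]-6-methoxycyclohexa-1,3-dien-1-yl]methanol F2.
   - Because the C2 oxygen can then no longer deliver the oxidant, the oxirane would be placed under reagent control by a Sharpless asymmetric epoxidation of the primary allylic alcohol (Ti(OiPr)4, D-(−)-diisopropyl tartrate, t-BuOOH, 4 Å molecular sieves, CH2Cl2, −20 °C). This tartrate enantiomer is the one that directs oxygen to the face carrying the methoxy group, giving [(1R,2S,3S,6R)-3-[(tert-butyldimethylsilyl)oxy]-2-methoxy-7-oxabicyclo[4.1.0]hept-4-en-1-yl]methanol F3.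
   - Benzoylation of F3 (BzCl, pyridine, CH2Cl2, 0 °C) would give 9.
   - The cost of this detour is that the titanium tartrate has to override the steric preference of the substrate for the opposite face.

2. Step 5 (directed epoxidation of the dienol). The vanadium peroxide may oxidise the secondary allylic carbinol to a dienone that aromatises, may attack the C4=C5 bond, or the Lewis-acidic metal may open the vinyl oxirane once formed. The fallback sets out from diol 5 and comes back at epoxy alcohol 8.
   - The primary allylic hydroxyl of 5 would serve as the metal-binding group in a Sharpless epoxidation with the same tartrate enantiomer (Ti(OiPr)4, D-(−)-diisopropyl tartrate, t-BuOOH, 4 Å molecular sieves, CH2Cl2, −20 °C). Face selection then rests on the chiral ligand and not on the ring carbinol. This would give (1S,2S,3S,6R)-3-[(tert-butyldimethylsilyl)oxy]-1-(hydroxymethyl)-7-oxabicyclo[4.1.0]hept-4-en-2-ol F4.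
   - Selective benzoylation of the primary hydroxyl of F4 (BzCl, 2,4,6-collidine, CH2Cl2, −78 °C) would give 8.

3. Step 8 (Mitsunobu inversion at the allylic C3 carbinol). Benzoate may attack in the SN2′ sense at C5, the phosphonium intermediate may eliminate, an acyloxyphosphonium pathway may give retention, or the acid may open the vinyl oxirane. The fallback sets out from allylic alcohol 10 and ends at target 12.
   - Activation is separated from displacement: mesylation (MsCl, Et3N, CH2Cl2, −20 °C) would give [(1R,2S,3S,6R)-3-(methanesulfonyloxy)-2-methoxy-7-oxabicyclo[4.1.0]hept-4-en-1-yl]methyl benzoate F5.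
   - Displacement with cesium benzoate (PhCO2Cs, 18-crown-6, toluene or DMF, rt to 50 °C) would then give 12 by SN2 inversion with a weakly basic carboxylate.

**Further compounds**

F1 | step 6 | ethyl (5S,6R)-5-[(tert-butyldimethylsilyl)oxy]-6-methoxycyclohexa-1,3-diene-1-carboxylate | CO[C@H]1[C@@H](O[Si](C)(C)C(C)(C)C)C=CC=C1C(=O)OCC
F2 | step 6 | [(5S,6R)-5-[(tert-butyldimethylsilyl)oxy]-6-methoxycyclohexa-1,3-dien-1-yl]methanol | CO[C@H]1[C@@H](O[Si](C)(C)C(C)(C)C)C=CC=C1CO
F3 | step 6 | [(1R,2S,3S,6R)-3-[(tert-butyldimethylsilyl)oxy]-2-methoxy-7-oxabicyclo[4.1.0]hept-4-en-1-yl]methanol | CO[C@H]1[C@@H](O[Si](C)(C)C(C)(C)C)C=C[C@H]2O[C@]21CO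
F4 | step 5 | (1S,2S,3S,6R)-3-[(tert-butyldimethylsilyl)oxy]-1-(hydroxymethyl)-7-oxabicyclo[4.1.0]hept-4-en-2-ol | O[C@H]1[C@@H](O[Si](C)(C)C(C)(C)C)C=C[C@H]2O[C@]21CO
F5 | step 8 | [(1R,2S,3S,6R)-3-(methanesulfonyloxy)-2-methoxy-7-oxabicyclo[4.1.0]hept-4-en-1-yl]methyl benzoate | CO[C@H]1[C@@H](OS(C)(=O)=O)C=C[C@H]2O[C@]21COC(=O)c1ccccc1
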